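**Assumption:** the target is the erythro (7″S,8″R) 8‑O‑4′ ether. Its tetralin is all‑trans (1S,2S,3R), with free phenols at C7 and on the guaiacyl ring of the side chain.

## Retrosynthetic overview
- The last step removes the two O‑benzyl‑type protecting groups (Bn and Cbz) by hydrogenolysis.
- The aryltetralin (bonds C1–C8a and C2–C3) comes from a radical‑cation [4+2] cross‑cyclodimerisation of two (E)‑propenylguaiacol units. The chain‑bearing propenylarene acts as dienophile, and an isoeugenyl carbonate acts as the diene/arene partner. The tetralin ring is closed last.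
- The erythro 8‑O‑4′ alcohol comes from dynamic kinetic asymmetric transfer hydrogenation of an α‑aryloxy propiophenone. That ketone comes from S_N2 of isoeugenol on an α‑bromoketone.
- All three guaiacyl units come from catechol via guaiacol and propiovanillone, with propionic acid supplying the C3 unit.

## Route

**Step 1**
Reactants: 1 catechol
Product: 2 guaiacol (2‑methoxyphenol)
Conditions: (MeO)2C=O (3 equiv), K2CO3 (cat.), 160 °C, sealed tube
Reagents that add atoms: dimethyl carbonate, COC(=O)OC (adds CH3)
Why: base‑catalysed O‑methylation by dimethyl carbonate is selective for mono‑methylation of catechol.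

**Step 2**
Reactants: 2 guaiacol; 3 propionic acid
Product: 4 propiovanillone (1‑(4‑hydroxy‑3‑methoxyphenyl)propan‑1‑one)
Conditions: BF3·OEt2, 80 °C, 3 h
Reagents that add atoms: none (propionic acid 3 is the acyl source)
Why: Friedel–Crafts acylation goes para to the strongly activating OH.

**Step 3**
Reactants: 4 propiovanillone
Product: 5 1‑(4‑benzyloxy‑3‑methoxyphenyl)propan‑1‑one
Conditions: BnBr, K2CO3, acetone, reflux
Reagents that add atoms: benzyl bromide, BrCc1ccccc1 (adds Bn)
Why: Williamson O‑benzylation masks the ring‑A phenol so it cannot interfere in the S_N2 step.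

**Step 4**
Reactants: 5
Product: 6 2‑bromo‑1‑(4‑benzyloxy‑3‑methoxyphenyl)propan‑1‑one (racemic)
Conditions: CuBr2 (2 equiv), EtOAc–CHCl3 1:1, reflux
Reagents that add atoms: copper(II) bromide, Br[Cu]Br (adds Br)
Why: CuBr2 brominates the ketone α‑position selectively and leaves the arene untouched.

**Step 5**
Reactants: 4
Product: 7 1‑(4‑hydroxy‑3‑methoxyphenyl)propan‑1‑ol (racemic)
Conditions: NaBH4, MeOH, 0 °C to rt
Reagents that add atoms: none
Why: simple hydride reduction of the aryl ketone.

**Step 6**
Reactants: 7
Product: 8 (E)‑isoeugenol
Conditions: TsOH·H2O (5 mol %), toluene, reflux, 30 min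
Reagents that add atoms: none
Why: E1 (via p‑quinone methide) dehydration gives the conjugated (E)‑propenylarene, which is favoured thermodynamically.

**Step 7**
Reactants: 8
Product: 9 (E)‑isoeugenyl benzyl carbonate
Conditions: CbzCl, pyridine, CH2Cl2, 0 °C
Reagents that add atoms: benzyl chloroformate, O=C(Cl)OCc1ccccc1 (adds CO2Bn)
Why: acylation gives an electron‑poor, hydrogenolysable phenol protecting group. It raises the styrene oxidation potential so that 9 is not oxidised in the radical‑cation step and serves only as the neutral partner.

**Step 8**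
Reactants: 6; 8
Product: 10 2‑[2‑methoxy‑4‑((E)‑prop‑1‑enyl)phenoxy]‑1‑(4‑benzyloxy‑3‑methoxyphenyl)propan‑1‑one (racemic)
Conditions: K2CO3, acetone–DMF, 50 °C
Reagents that add atoms: none
Why: Williamson (S_N2) etherification joins the phenoxide of 8 to the α‑bromoketone. The propenyl group is inert under these conditions.

**Step 9**
Reactants: 10
Product: 11 (1S,2R)‑1‑(4‑benzyloxy‑3‑methoxyphenyl)‑2‑[2‑methoxy‑4‑((E)‑prop‑1‑enyl)phenoxy]propan‑1‑ol
Conditions: RuCl[(R,R)‑TsDPEN](p‑cymene) (1 mol %), HCO2H–Et3N 5:2, CH2Cl2, 40 °C
Reagents that add atoms: none (formate supplies H only)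
Why: Noyori–Ikariya asymmetric transfer hydrogenation combined with dynamic kinetic resolution. The acidic α‑aryloxy stereocentre epimerises faster than it is reduced, and the chiral Ru–H selects one carbonyl face, setting both C7″ (S) and C8″ (R) (erythro) as a single enantiomer; the catalyst enantiomer is chosen to give this outcome.

**Step 10**
Reactants: 11 (1 equiv); 9 (3 equiv)
Product: 12 benzyl carbonate of the tetralin (7″S,8″R side chain; tetralin 1S,2S,3R all‑trans), with the chain on the ring‑B 4′‑O and Bn on ring A
Conditions: Ru(bpz)3(PF6)2 (1 mol %), air, CH2Cl2–MeNO2 4:1 (0.05 M), blue LEDs, 25 °C; then preparative HPLC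
Reagents that add atoms: none (O2 is only the terminal oxidant)
Why: radical‑cation Diels–Alder‑type cross‑cyclodimerisation. The styrene of 11 is the most easily oxidised partner, and its radical cation is attacked at C8′ by the arene‑bearing alkene of 9; the resulting distonic radical cation closes onto ring‑C carbon C6′ (para to OMe). Electron transfer from a fresh molecule of 11 then propagates the chain, and a 1,3‑H shift rearomatises the ring.
Proposed new method: the cross‑selective version rests on the oxidation‑potential difference between 11 (alkyl aryl ether styrene) and 9 (carbonate styrene), plus excess 9 to suppress homodimerisation of 11. The closest known reaction type is radical‑cation [4+2]/[2+2] cyclodimerisation of anethole‑type styrenes. E‑alkene geometry and aryl‑endo closure place Ar/Me1 trans and Me/Me trans, giving all‑trans. The remote side chain does not control the tetralin face, so roughly 1:1 diastereomers (tetralin 1S,2S,3R versus 1R,2R,3S) form and the desired one is separated by HPLC.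

**Step 11**
Reactants: 12
Product: 13 target
Conditions: H2 (1 atm), 10 % Pd/C, EtOAc–EtOH, rt
Reagents that add atoms: none
Why: hydrogenolysis removes the O‑benzyl ether (ring A) and the aryl benzyl carbonate (ring C, via loss of CO2). The benzylic alcohol, diaryl ether and all stereocentres are untouched under neutral conditions.

## Compound list
1 | catechol | Oc1ccccc1O | starting material
2 | guaiacol | COc1ccccc1O | intermediate
3 | propionic acid | CCC(=O)O | starting material
4 | propiovanillone, 1‑(4‑hydroxy‑3‑methoxyphenyl)propan‑1‑one | CCC(=O)c1ccc(O)c(OC)c1 | intermediate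
5 | 1‑(4‑benzyloxy‑3‑methoxyphenyl)propan‑1‑one | CCC(=O)c1ccc(OCc2ccccc2)c(OC)c1 | intermediate
6 | 2‑bromo‑1‑(4‑benzyloxy‑3‑methoxyphenyl)propan‑1‑one (rac) | CC(Br)C(=O)c1ccc(OCc2ccccc2)c(OC)c1 | intermediate
7 | 1‑(4‑hydroxy‑3‑methoxyphenyl)propan‑1‑ol (rac) | CCC(O)c1ccc(O)c(OC)c1 | intermediate
8 | (E)‑isoeugenol | C/C=C/c1ccc(O)c(OC)c1 | intermediate
9 | (E)‑isoeugenyl benzyl carbonate | C/C=C/c1ccc(OC(=O)OCc2ccccc2)c(OC)c1 | intermediate
10 | α‑aryloxy propiophenone (rac) | CC(Oc1ccc(/C=C/C)cc1OC)C(=O)c1ccc(OCc2ccccc2)c(OC)c1 | intermediate
11 | (1S,2R)‑erythro alcohol | COc1cc([C@H](O)[C@@H](C)Oc2ccc(/C=C/C)cc2OC)ccc1OCc1ccccc1 | intermediate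
12 | protected aryltetralin | COc1cc([C@H](O)[C@@H](C)Oc2ccc([C@H]3c4cc(OC(=O)OCc5ccccc5)c(OC)cc4C[C@@H](C)[C@@H]3C)cc2OC)ccc1OCc1ccccc1 | intermediate
13 | target (CID53359464) | COc1cc([C@H](O)[C@@H](C)Oc2ccc([C@H]3c4cc(O)c(OC)cc4C[C@@H](C)[C@@H]3C)cc2OC)ccc1O | target

## Totals
Total steps: 11. Longest linear sequence: 8 (steps 1, 2, 3, 4, 8, 9, 10, 11).

## Three steps most likely to fail
1. **Step 10 (radical‑cation cross [4+2]).** Cyclobutane [2+2] products, homodimer of 11 and diastereomer mixtures may dominate.
   Fallback (different approach): homodimerise carbonate 9 (or the corresponding Bn ether) by radical‑cation [4+2] to give the symmetrical all‑trans tetralin. Hydrogenolyse it to the bisphenol, mono‑alkylate with 6 and separate the regioisomers. Then run the DKR‑ATH and a final hydrogenolysis, so the chain is added last.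
2. **Step 9 (DKR‑ATH of the α‑aryloxy ketone).** Epimerisation may be too slow for an efficient DKR, or the erythro/threo selectivity may be poor.
   Fallback (different approach): Shi asymmetric epoxidation of (E)‑4‑benzyloxy‑3‑methoxy‑1‑propenylbenzene gives the trans‑epoxide. Open it at C8 with the phenoxide of 8 under Cs2CO3. Anti opening gives the erythro alcohol directly.
3. **Step 6 (dehydration of a p‑hydroxybenzylic alcohol).** Isoeugenol dimerises or oligomerises under acid via the quinone methide.
   Fallback (different approach): dehydrate the O‑TBS ether of the carbinol (or of the Bn‑free ketone 4‑derived carbinol) through a mesylate/elimination sequence with no free phenol. Then release 8 with TBAF, avoiding the quinone‑methide pathway.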